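Everything rests on disconnecting the aryl ether bond O1–C8a of ring C. A palladium-catalysed intramolecular C–O coupling joins the C2 hydroxyl, already set as R by reduction of an aryl ketone, to the brominated C8a of ring A and closes ring C without touching the C2–O bond. The feature exploited is that O1 sits on an aromatic carbon of ring A while C4 can be held as a carbinol, so no C4 ketone is present that could open ring C and scramble C2. The precursor is a 1-aryl-3-(2-bromoaryl)propane-1,3-diol whose C4 oxygen is silylated, leaving one hydroxyl for palladium, and whose O5 is benzylated, allowing a neutral hydrogenolytic finish.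

Key step: step 9

Remark: flavanone numbering (O1, C2, C3, C4, C4a, C5–C8, C8a) is used at every stage; the C4 carbinol is made racemic and erased in step 11, so 14, 15 and 16 are pairs of C4 epimers, each R at C2.

Step 1
Reactants: 1 1-(benzyloxy)-2-bromobenzene; 2 4-bromo-2,6-dimethoxybenzaldehyde
Product: 4 rac-[2-(benzyloxy)phenyl](4-bromo-2,6-dimethoxyphenyl)methanol, via [2-(benzyloxy)phenyl]magnesium bromide 3 (not isolated)
Conditions: Mg, I2 (cat.), THF, reflux; then 2, THF, 0 °C → rt; aq. NH4Cl
Reagents that add atoms: none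
Why: Grignard addition: the arylmagnesium bromide should add to the aldehyde at 0 °C much faster than it can exchange with the aryl bromide of 2, giving the diaryl carbinol.

Step 2
Reactants: 4 rac-[2-(benzyloxy)phenyl](4-bromo-2,6-dimethoxyphenyl)methanol
Product: 5 2-[2-(benzyloxy)benzyl]-5-bromo-1,3-dimethoxybenzene
Conditions: Et3SiH, CF3CO2H, CH2Cl2, 0 °C
Reagents that add atoms: none
Why: Ionic hydrogenation: acid should ionise the doubly benzylic carbinol to a cation stabilised by the two ortho methoxy groups, and hydride transfer from the silane then gives a diarylmethane whose two free positions on ring A are equivalent.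

Step 3
Reactants: 5 2-[2-(benzyloxy)benzyl]-5-bromo-1,3-dimethoxybenzene
Product: 7 3-[2-(benzyloxy)benzyl]-6-bromo-2,4-dimethoxybenzaldehyde, via aryl iminium chloride 6 (not isolated)
Conditions: POCl3, DMF, 90 °C; then ice–water, rt
Reagents that add atoms: N,N-dimethylformamide CN(C)C=O; water O
Why: Vilsmeier–Haack formylation: the chloroiminium ion should attack ring A, the only doubly alkoxy-activated ring, at one of its two symmetry-equivalent positions (ortho to one methoxy, para to the other, next to bromine), so the benzyl group ends up at C6 and the formyl carbon becomes C4.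

Step 4
Reactants: 7 3-[2-(benzyloxy)benzyl]-6-bromo-2,4-dimethoxybenzaldehyde
Product: 8 3-[2-(benzyloxy)benzyl]-6-bromo-2-hydroxy-4-methoxybenzaldehyde
Conditions: MgI2, Et2O–toluene, 50 °C; then 1 M HCl
Reagents that add atoms: none
Why: Chelation-controlled ether cleavage: magnesium should bridge the formyl oxygen and the neighbouring methoxy oxygen, so that iodide demethylates only this position (the later O5) and spares the para methoxy group and the non-chelating benzyl ether.

Step 5
Reactants: 8 3-[2-(benzyloxy)benzyl]-6-bromo-2-hydroxy-4-methoxybenzaldehyde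
Product: 9 2-(benzyloxy)-3-[2-(benzyloxy)benzyl]-6-bromo-4-methoxybenzaldehyde
Conditions: BnBr, K2CO3, DMF, 50 °C
Reagents that add atoms: benzyl bromide BrCc1ccccc1
Why: Williamson etherification of the phenoxide should give the benzyl ether, so that every oxygen to be freed at the end carries a hydrogenolysable group and the 7-methoxy group is the only methyl ether.

Step 6
Reactants: 10 1-[4-(benzyloxy)phenyl]ethanone; 9 2-(benzyloxy)-3-[2-(benzyloxy)benzyl]-6-bromo-4-methoxybenzaldehyde
Product: 12 rac-3-{2-(benzyloxy)-3-[2-(benzyloxy)benzyl]-6-bromo-4-methoxyphenyl}-1-[4-(benzyloxy)phenyl]-3-hydroxypropan-1-one, via lithium 1-[4-(benzyloxy)phenyl]ethenolate 11 (not isolated)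
Conditions: LiN(iPr)2, THF, −78 °C; then 9, −78 °C; AcOH, −78 °C
Reagents that add atoms: none
Why: Directed aldol addition: the preformed lithium enolate of the methyl ketone should add to the non-enolisable aldehyde at −78 °C, and quenching cold with acetic acid should prevent retro-aldol cleavage and dehydration.

Step 7
Reactants: 12 rac-3-{2-(benzyloxy)-3-[2-(benzyloxy)benzyl]-6-bromo-4-methoxyphenyl}-1-[4-(benzyloxy)phenyl]-3-hydroxypropan-1-one
Product: 13 rac-3-{2-(benzyloxy)-3-[2-(benzyloxy)benzyl]-6-bromo-4-methoxyphenyl}-1-[4-(benzyloxy)phenyl]-3-[(tert-butyldimethylsilyl)oxy]propan-1-one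
Conditions: TBSOTf, 2,6-lutidine, CH2Cl2, −78 → 0 °C
Reagents that add atoms: tert-butyldimethylsilyl trifluoromethanesulfonate CC(C)(C)[Si](C)(C)OS(=O)(=O)C(F)(F)F
Why: O-Silylation with a silyl triflate and a hindered base should cap the crowded C4 hydroxyl without β-elimination, leaving a ketone free of OH groups for the reduction and, later, a single hydroxyl for the coupling.

Step 8
Reactants: 13 rac-3-{2-(benzyloxy)-3-[2-(benzyloxy)benzyl]-6-bromo-4-methoxyphenyl}-1-[4-(benzyloxy)phenyl]-3-[(tert-butyldimethylsilyl)oxy]propan-1-one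
Product: 14 (1R,3RS)-3-{2-(benzyloxy)-3-[2-(benzyloxy)benzyl]-6-bromo-4-methoxyphenyl}-1-[4-(benzyloxy)phenyl]-3-[(tert-butyldimethylsilyl)oxy]propan-1-ol
Conditions: (S)-tetrahydro-1-methyl-3,3-diphenyl-1H,3H-pyrrolo[1,2-c][1,3,2]oxazaborole (10 mol %), BH3·SMe2, THF, −20 °C; then MeOH
Reagents that add atoms: none
Why: Corey–Bakshi–Shibata reduction: the ketone should bind the oxazaborolidine–borane complex with the aryl group in the position of the large substituent, so that hydride is delivered to one face under catalyst control and the future C2 carbinol is formed as R in both C4 epimers.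

Step 9
Reactants: 14 (1R,3RS)-3-{2-(benzyloxy)-3-[2-(benzyloxy)benzyl]-6-bromo-4-methoxyphenyl}-1-[4-(benzyloxy)phenyl]-3-[(tert-butyldimethylsilyl)oxy]propan-1-ol
Product: 15 (2R,4RS)-5-(benzyloxy)-6-[2-(benzyloxy)benzyl]-2-[4-(benzyloxy)phenyl]-4-[(tert-butyldimethylsilyl)oxy]-7-methoxychromane
Conditions: Pd(OAc)2 (5 mol %), 2-(di-tert-butylphosphino)-1,1'-binaphthyl (6 mol %), Cs2CO3, toluene, 70 °C
Reagents that add atoms: none
Why: Zerovalent palladium, generated from Pd(OAc)2 and the phosphine, should add oxidatively to the C8a–Br bond; the C2 hydroxyl then binds divalent palladium, Cs2CO3 takes its proton, and C–O reductive elimination releases the aryl ether. The closest known reaction type is the Buchwald–Hartwig-type intramolecular etherification of aryl bromides with secondary alcohols, which gives 2-substituted chromans. Ring C is closed as a six-membered cyclic ether through a seven-membered oxapalladacycle, the tethered alkoxide ending on C8a (exo mode, O1–C8a the only new bond). No stereocentre is created: C2 stays R because its C–O bond is never cleaved, and C4 is a temporary centre present as both epimers. The step needs reductive elimination to outrun β-hydride elimination of the secondary benzylic alkoxide, which the bulky electron-rich biaryl phosphine favours. Chemoselectivity is secured in the substrate, since the C4 oxygen is silylated, so that no second alkoxide next to the C–Br bond can chelate palladium or pass a hydride to it.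

Step 10
Reactants: 15 (2R,4RS)-5-(benzyloxy)-6-[2-(benzyloxy)benzyl]-2-[4-(benzyloxy)phenyl]-4-[(tert-butyldimethylsilyl)oxy]-7-methoxychromane
Product: 16 (2R,4RS)-5-(benzyloxy)-6-[2-(benzyloxy)benzyl]-2-[4-(benzyloxy)phenyl]-7-methoxychroman-4-ol
Conditions: Bu4NF, THF, 0 °C → rt
Reagents that add atoms: none
Why: Fluoride-induced desilylation should free the C4 hydroxyl under non-acidic conditions, under which this electron-rich benzylic alcohol does not ionise and the aryl benzyl ethers and C2 stay intact.

Step 11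
Reactants: 16 (2R,4RS)-5-(benzyloxy)-6-[2-(benzyloxy)benzyl]-2-[4-(benzyloxy)phenyl]-7-methoxychroman-4-ol
Product: 17 (2R)-5-(benzyloxy)-6-[2-(benzyloxy)benzyl]-2-[4-(benzyloxy)phenyl]-7-methoxychroman-4-one
Conditions: Dess–Martin periodinane, NaHCO3, CH2Cl2, 0 °C → rt
Reagents that add atoms: none
Why: Dess–Martin oxidation under bicarbonate buffer should turn both C4 epimers into the same ketone, and the mild, nearly neutral conditions should not open ring C, so C2 stays R.

Step 12
Reactants: 17 (2R)-5-(benzyloxy)-6-[2-(benzyloxy)benzyl]-2-[4-(benzyloxy)phenyl]-7-methoxychroman-4-one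
Product: 18 (+)-methylphelligrin A [(2R)-5-hydroxy-6-(2-hydroxybenzyl)-2-(4-hydroxyphenyl)-7-methoxychroman-4-one]
Conditions: H2 (1 atm), Pd/C (10 wt %), EtOAc, rt
Reagents that add atoms: none
Why: Catalytic hydrogenolysis should cleave the three primary aryl benzyl ethers faster than the hindered secondary C2–O1 bond, and its neutral medium avoids the base-induced retro-oxa-Michael opening and the Lewis-acid ionisation at C2 that could racemise the flavanone.

Compound list

1 | 1-(benzyloxy)-2-bromobenzene | Brc1ccccc1OCc1ccccc1 | starting material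
2 | 4-bromo-2,6-dimethoxybenzaldehyde | COc1cc(Br)cc(OC)c1C=O | starting material
3 | [2-(benzyloxy)phenyl]magnesium bromide | Br[Mg]c1ccccc1OCc1ccccc1 | intermediate (not isolated)
4 | rac-[2-(benzyloxy)phenyl](4-bromo-2,6-dimethoxyphenyl)methanol | COc1cc(Br)cc(OC)c1C(O)c1ccccc1OCc1ccccc1 | intermediate
5 | 2-[2-(benzyloxy)benzyl]-5-bromo-1,3-dimethoxybenzene | COc1cc(Br)cc(OC)c1Cc1ccccc1OCc1ccccc1 | intermediate
6 | N-({3-[2-(benzyloxy)benzyl]-6-bromo-2,4-dimethoxyphenyl}methylidene)-N-methylmethanaminium chloride | COc1cc(Br)c(C=[N+](C)C)c(OC)c1Cc1ccccc1OCc1ccccc1.[Cl-] | intermediate (not isolated)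
7 | 3-[2-(benzyloxy)benzyl]-6-bromo-2,4-dimethoxybenzaldehyde | COc1cc(Br)c(C=O)c(OC)c1Cc1ccccc1OCc1ccccc1 | intermediate
8 | 3-[2-(benzyloxy)benzyl]-6-bromo-2-hydroxy-4-methoxybenzaldehyde | COc1cc(Br)c(C=O)c(O)c1Cc1ccccc1OCc1ccccc1 | intermediate
9 | 2-(benzyloxy)-3-[2-(benzyloxy)benzyl]-6-bromo-4-methoxybenzaldehyde | COc1cc(Br)c(C=O)c(OCc2ccccc2)c1Cc1ccccc1OCc1ccccc1 | intermediate
10 | 1-[4-(benzyloxy)phenyl]ethanone | CC(=O)c1ccc(OCc2ccccc2)cc1 | starting material
11 | lithium 1-[4-(benzyloxy)phenyl]ethenolate | [Li]OC(=C)c1ccc(OCc2ccccc2)cc1 | intermediate (not isolated)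
12 | rac-3-{2-(benzyloxy)-3-[2-(benzyloxy)benzyl]-6-bromo-4-methoxyphenyl}-1-[4-(benzyloxy)phenyl]-3-hydroxypropan-1-one | COc1cc(Br)c(C(O)CC(=O)c2ccc(OCc3ccccc3)cc2)c(OCc2ccccc2)c1Cc1ccccc1OCc1ccccc1 | intermediate
13 | rac-3-{2-(benzyloxy)-3-[2-(benzyloxy)benzyl]-6-bromo-4-methoxyphenyl}-1-[4-(benzyloxy)phenyl]-3-[(tert-butyldimethylsilyl)oxy]propan-1-one | COc1cc(Br)c(C(O[Si](C)(C)C(C)(C)C)CC(=O)c2ccc(OCc3ccccc3)cc2)c(OCc2ccccc2)c1Cc1ccccc1OCc1ccccc1 | intermediate
14 | (1R,3RS)-3-{2-(benzyloxy)-3-[2-(benzyloxy)benzyl]-6-bromo-4-methoxyphenyl}-1-[4-(benzyloxy)phenyl]-3-[(tert-butyldimethylsilyl)oxy]propan-1-ol (both C3 epimers, R at the free carbinol) | COc1cc(Br)c(C(O[Si](C)(C)C(C)(C)C)C[C@@H](O)c2ccc(OCc3ccccc3)cc2)c(OCc2ccccc2)c1Cc1ccccc1OCc1ccccc1 | intermediate (precursor of the key step)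
15 | (2R,4RS)-5-(benzyloxy)-6-[2-(benzyloxy)benzyl]-2-[4-(benzyloxy)phenyl]-4-[(tert-butyldimethylsilyl)oxy]-7-methoxychromane (both C4 epimers) | COc1cc2c(c(OCc3ccccc3)c1Cc1ccccc1OCc1ccccc1)C(O[Si](C)(C)C(C)(C)C)C[C@H](c1ccc(OCc3ccccc3)cc1)O2 | intermediate (product of the key step)
16 | (2R,4RS)-5-(benzyloxy)-6-[2-(benzyloxy)benzyl]-2-[4-(benzyloxy)phenyl]-7-methoxychroman-4-ol (both C4 epimers) | COc1cc2c(c(OCc3ccccc3)c1Cc1ccccc1OCc1ccccc1)C(O)C[C@H](c1ccc(OCc3ccccc3)cc1)O2 | intermediate
17 | (2R)-5-(benzyloxy)-6-[2-(benzyloxy)benzyl]-2-[4-(benzyloxy)phenyl]-7-methoxychroman-4-one | COc1cc2c(c(OCc3ccccc3)c1Cc1ccccc1OCc1ccccc1)C(=O)C[C@H](c1ccc(OCc3ccccc3)cc1)O2 | intermediate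
18 | (+)-methylphelligrin A, (2R)-5-hydroxy-6-(2-hydroxybenzyl)-2-(4-hydroxyphenyl)-7-methoxychroman-4-one | COc1cc2c(c(O)c1Cc1ccccc1O)C(=O)C[C@H](c1ccc(O)cc1)O2 | target

Total step count: 12. Longest linear sequence: 12 steps (from 1 or 2 to 18; ketone 10 enters at step 6).

Steps most likely to fail

1. Step 9. The palladium alkoxide of the secondary benzylic alcohol may undergo β-hydride elimination faster than C–O reductive elimination, which would oxidise the carbinol and reduce the C–Br bond. Oxidative addition next to the crowded silyloxy-bearing carbon may be slow, and the silyl group may migrate to the C2 oxygen under base. Fallback: form the other bond of the ether oxygen, O1–C2, by Mitsunobu ring closure with inversion. It sets out from ketone 13. Reduction as in step 8, but with the (R)-configured oxazaborolidine, should give the (1S,3RS)-alcohol F1. Miyaura borylation (bis(pinacolato)diboron, Pd(dppf)Cl2, KOAc, dioxane, 80 °C) should give the pinacol boronate F2, and oxidation with NaBO3·4H2O in THF–water should give the phenol F3. PPh3 and diisopropyl azodicarboxylate (THF, 0 °C) should then close ring C by SN2 attack of the phenol oxygen at C2 with inversion, which gives the R configuration and returns to the route at 15.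

2. Step 3. Electrophilic attack at a ring position flanked by bromine and methoxy may be sluggish, and prolonged heating in POCl3 may erode the benzyl ether. Fallback: halogenation followed by metalation. From 5, N-iodosuccinimide in MeCN should iodinate the same activated position to give the aryl iodide F4. Iodine–magnesium exchange with iPrMgCl·LiCl (THF, −40 °C), which leaves the bromide alone, and quenching with DMF should give 7, where the route is rejoined.

3. Step 8. Enantioface discrimination may be incomplete, because the electron-rich 4-alkoxyphenyl ketone is reduced slowly by the catalyst–borane complex and uncatalysed borane reduction can compete. Fallback: asymmetric transfer hydrogenation of 13 with RuCl(p-cymene)[(R,R)-TsDPEN] and HCO2H/Et3N (CH2Cl2, rt). This is a metal–ligand bifunctional hydride transfer with a different mode of face recognition; it leads from 13 directly to 14 and makes no new compound (F0).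

Further compounds

F1 | step 9 | (1S,3RS)-3-{2-(benzyloxy)-3-[2-(benzyloxy)benzyl]-6-bromo-4-methoxyphenyl}-1-[4-(benzyloxy)phenyl]-3-[(tert-butyldimethylsilyl)oxy]propan-1-ol | COc1cc(Br)c(C(O[Si](C)(C)C(C)(C)C)C[C@H](O)c2ccc(OCc3ccccc3)cc2)c(OCc2ccccc2)c1Cc1ccccc1OCc1ccccc1
F2 | step 9 | (1S,3RS)-3-{2-(benzyloxy)-3-[2-(benzyloxy)benzyl]-4-methoxy-6-(4,4,5,5-tetramethyl-1,3,2-dioxaborolan-2-yl)phenyl}-1-[4-(benzyloxy)phenyl]-3-[(tert-butyldimethylsilyl)oxy]propan-1-ol | COc1cc(B2OC(C)(C)C(C)(C)O2)c(C(O[Si](C)(C)C(C)(C)C)C[C@H](O)c2ccc(OCc3ccccc3)cc2)c(OCc2ccccc2)c1Cc1ccccc1OCc1ccccc1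
F3 | step 9 | 3-(benzyloxy)-4-[2-(benzyloxy)benzyl]-2-{(1RS,3S)-3-[4-(benzyloxy)phenyl]-1-[(tert-butyldimethylsilyl)oxy]-3-hydroxypropyl}-5-methoxyphenol | COc1cc(O)c(C(O[Si](C)(C)C(C)(C)C)C[C@H](O)c2ccc(OCc3ccccc3)cc2)c(OCc2ccccc2)c1Cc1ccccc1OCc1ccccc1
F4 | step 3 | 2-[2-(benzyloxy)benzyl]-5-bromo-4-iodo-1,3-dimethoxybenzene | COc1cc(Br)c(I)c(OC)c1Cc1ccccc1OCc1ccccc1
F0 | step 8 | none | none
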